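**Plan**
- Retrosynthesis cuts, in order: the C8–O ester bond to the orsellinate, the O2–C3 bond of the pyran, the C1=C8a double bond, the C4a–C4 bond to the enyne chain, the C6 and C8a oxygens (back to a diene), the C7 methyl (back to a carboxyl), and last the C7–O and C8–O bonds, which leads to benzoic acid.
- Enabling feature: on the carbocycle C4a–C5–C6–C7–C8–C8a the tertiary C7 carbinol, which carries a one-carbon substituent, and the C8 oxygen are adjacent and cis. This is the pattern of an ipso,ortho cis-dihydrodiol of benzoic acid whose carboxyl carbon becomes the methyl group.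
- Forward: the carbocycle is taken intact from the arene. Its diene C8a=C4a–C5=C6 is oxidised with singlet oxygen, C4a is alkynylated, C8a is homologated by C1, and the pyran ring (O2, C1, C8a, C4a, C4, C3) closes by 6-endo attack of the C1 enol oxygen on the alkyne. The orsellinate is attached to C8 last.
- Stereochemistry: C7 and C8 (7R,8R in the target) both come from the enzymatic dihydroxylation, and no later step breaks a bond at either centre. The transient stereocentres at C6 and C8a are erased.

Key step: step 1

Numbering: the isochromene numbering of the target is used for every intermediate; the former ipso carbon of benzoic acid is C7 and the oxidised ortho carbon is C8.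
Assumption: the amine-induced opening of the endoperoxide is taken to start at the less hindered bridgehead hydrogen C8a–H; the first fallback covers the other outcome.

**Route**

Step 1
Reactants: 1 benzoic acid
Product: 2 (1S,2R)-1,2-dihydroxycyclohexa-3,5-diene-1-carboxylic acid
Conditions: growing whole cells of Cupriavidus necator B9, mineral salts medium, fructose as carbon source, sodium benzoate feed (1 neutralised with NaOH), air, 30 °C, pH 7; cells removed, pH 3, EtOAc extraction
Reagents that add atoms: dioxygen, O=O
Why: Benzoate 1,2-dioxygenase, a Rieske non-haem iron enzyme, binds benzoate through its carboxylate and, with two electrons passed from NADH via the [2Fe–2S] cluster to the mononuclear divalent iron, transfers both atoms of one O2 molecule suprafacially to the ipso carbon and one ortho carbon. The closest known reaction type is arene cis-dihydroxylation by Rieske dioxygenases, and this very oxidation of benzoate by the B9 strain is established on preparative scale. No ring is closed: the benzene ring is dearomatised to the cyclohexa-3,5-diene that becomes the carbocycle of the target, and the two C–O bonds that become C7–O and C8–O are formed. Both stereocentres are set by the enzyme pocket, which fixes the face of oxygen delivery and so should give the cis diol as the (1S,2R) enantiomer only. The step needs ipso,ortho regiochemistry and must stop at the diol; the first is secured by the carboxylate anchor, the second by the strain's lack of the diol dehydrogenase that would decarboxylate 2 to catechol, and the quaternary carbinol blocks simple dehydrative rearomatisation.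

Step 2
Reactants: 2 (1S,2R)-1,2-dihydroxycyclohexa-3,5-diene-1-carboxylic acid
Product: 3 (3aS,7aR)-2,2-dimethyl-3a,7a-dihydro-1,3-benzodioxole-3a-carboxylic acid
Conditions: 2,2-dimethoxypropane, TsOH·H2O (cat.), acetone, 0 °C to rt
Reagents that add atoms: 2,2-dimethoxypropane, COC(C)(C)OC
Why: Acid-catalysed transketalisation (acetonide formation) engages the cis-1,2-diol as a five-membered dioxolane, leaves the carboxylic acid free and removes the risk of acid-promoted aromatisation of the free diene diol.

Step 3
Reactants: 3 (3aS,7aR)-2,2-dimethyl-3a,7a-dihydro-1,3-benzodioxole-3a-carboxylic acid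
Product: 4 [(3aR,7aR)-2,2-dimethyl-3a,7a-dihydro-1,3-benzodioxol-3a-yl]methanol
Conditions: LiAlH4, THF, 0 °C to 40 °C; aqueous NaOH work-up
Reagents that add atoms: none
Why: LiAlH4 reduction of the carboxylic acid to the primary alcohol should be clean because the diene is not conjugated with the carboxyl group and the ketal is inert to hydride.

Step 4
Reactants: 4 [(3aR,7aR)-2,2-dimethyl-3a,7a-dihydro-1,3-benzodioxol-3a-yl]methanol
Product: 5 [(3aR,7aR)-2,2-dimethyl-3a,7a-dihydro-1,3-benzodioxol-3a-yl]methyl trifluoromethanesulfonate
Conditions: (CF3SO2)2O, pyridine, CH2Cl2, −40 °C to 0 °C; cold aqueous work-up, used crude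
Reagents that add atoms: trifluoromethanesulfonic anhydride, O=S(=O)(OS(=O)(=O)C(F)(F)F)C(F)(F)F
Why: O-Sulfonylation of the primary hydroxyl installs a leaving group reactive enough to offset the neopentyl-type, β-oxygenated position in the following displacement.

Step 5
Reactants: 5 [(3aR,7aR)-2,2-dimethyl-3a,7a-dihydro-1,3-benzodioxol-3a-yl]methyl trifluoromethanesulfonate
Product: 6 (3aS,7aR)-2,2,3a-trimethyl-3a,7a-dihydro-1,3-benzodioxole
Conditions: LiBHEt3, THF, −78 °C to 0 °C
Reagents that add atoms: none
Why: SN2 displacement of the primary triflate by hydride (LiBHEt3 reduction of a sulfonate) turns the former carboxyl carbon into the C7 methyl group without touching C7, and a polar path is chosen because the corresponding primary radical would suffer 1,2-vinyl shift and ring expansion.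

Step 6
Reactants: 6 (3aS,7aR)-2,2,3a-trimethyl-3a,7a-dihydro-1,3-benzodioxole
Product: 7 endoperoxide with the O–O bridge from C6 to C8a on the face opposite the ketal oxygens
Conditions: O2, visible light, 5,10,15,20-tetraphenylporphyrin (cat.), CH2Cl2, −20 °C
Reagents that add atoms: dioxygen, O=O
Why: Photosensitised [4+2] cycloaddition of singlet oxygen to the s-cis diene C8a=C4a–C5=C6 should occur anti to the two ketal oxygens, as is usual for arene cis-diol acetonides, and because the new C6 and C8a stereocentres are both destroyed later the face selectivity affects only the homogeneity of the intermediates.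

Step 7
Reactants: 7 endoperoxide with the O–O bridge from C6 to C8a
Product: 8 hydroxy enone with the ketone at C8a and the hydroxyl at C6
Conditions: Et3N, CH2Cl2, 0 °C
Reagents that add atoms: none
Why: Kornblum–DeLaMare rearrangement, in which the amine removes a bridgehead hydrogen anti-periplanar to the O–O bond, should start at the less hindered C8a–H (flanked by the C8 methine, not by the quaternary C7), so that C8a becomes the ketone and the C6 oxygen is released as a hydroxyl of unchanged configuration.

Step 8
Reactants: 8 hydroxy enone with the ketone at C8a and the hydroxyl at C6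
Product: 9 α-iodo enone carrying iodine at C4a
Conditions: I2, pyridine/CH2Cl2 (1:1), 0 °C to rt; aqueous Na2S2O3 work-up
Reagents that add atoms: iodine, II
Why: Johnson α-iodination of an enone (conjugate addition of pyridine at C5, iodination of the enolate at C4a, elimination of pyridine) places iodine on the α-carbon C4a and tolerates a free γ-hydroxyl.

Step 9
Reactants: 10 3-(trimethylsilyl)propynal; 11 tert-butyl (triphenylphosphoranylidene)acetate
Product: 12 tert-butyl (E)-5-(trimethylsilyl)pent-2-en-4-ynoate
Conditions: CH2Cl2, 0 °C to rt
Reagents that add atoms: none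
Why: Wittig olefination of the ynal with the ester-stabilised ylide should give mainly the (E)-enoate, the minor (Z)-isomer being removed by chromatography.

Step 10
Reactants: 12 tert-butyl (E)-5-(trimethylsilyl)pent-2-en-4-ynoate
Product: 13 tert-butyl (E)-pent-2-en-4-ynoate
Conditions: K2CO3 (cat.), MeOH, 0 °C
Reagents that add atoms: none
Why: Methoxide-mediated protodesilylation of the alkynylsilane is fast at 0 °C, while the hindered tert-butyl ester resists transesterification and slows conjugate addition of methanol.

Step 11
Reactants: 9 α-iodo enone carrying iodine at C4a; 13 tert-butyl (E)-pent-2-en-4-ynoate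
Product: 14 alkynyl enone carrying the (E)-enyne ester chain at C4a
Conditions: Pd(PPh3)2Cl2 (5 mol %), CuI (10 mol %), i-Pr2NH, THF, 0 °C
Reagents that add atoms: none
Why: Sonogashira coupling should be facile because zerovalent palladium inserts readily into the electron-poor C4a–I bond of an α-iodoenone at 0 °C and the copper acetylide then delivers the C4a–C4 bond without disturbing the free hydroxyl or the enoate.

Step 12
Reactants: 14 alkynyl enone carrying the (E)-enyne ester chain at C4a
Product: 15 methoxymethylene dienol ether (C8a=C1H–OMe; both geometries)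
Conditions: (methoxymethyl)triphenylphosphonium chloride (4 equiv), KN(SiMe3)2 (3.8 equiv), THF, −78 °C to 0 °C; pH 7 buffer work-up
Reagents that add atoms: (methoxymethyl)triphenylphosphonium chloride, COC[P+](c1ccccc1)(c1ccccc1)c1ccccc1.[Cl-]
Why: Wittig methoxymethylenation of the C8a ketone with excess ylide (the first equivalent only deprotonates the C6 hydroxyl) introduces C1 as a methyl enol ether, and C8 should be safe because the cis ring fusion is the preferred one and the ketal holds the C7–O bond near the nodal plane of any C8 enolate, which disfavours β-elimination.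

Step 13
Reactants: 15 methoxymethylene dienol ether
Product: 16 methoxy dienone with the ketone at C6
Conditions: Dess–Martin periodinane, pyridine, CH2Cl2, 0 °C to rt
Reagents that add atoms: none
Why: Dess–Martin oxidation of the secondary allylic C6 alcohol, buffered with pyridine to protect the acid-labile dienol ether, should give the push–pull dienone in which C6 carries the ketone of the target.

Step 14
Reactants: 16 methoxy dienone with the ketone at C6
Product: 18 azaphilone acetonide (7,8-O-isopropylidene derivative of 19), via hydroxymethylene dienone 17 (not isolated)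
Conditions: TsOH·H2O (1 equiv), THF/H2O (9:1), rt; then AuCl3 (5 mol %), rt
Reagents that add atoms: water, O
Why: Acid hydrolysis of the doubly vinylogous methyl ester (water adds at C1, methanol leaves) erases the enol ether geometry and frees the vinylogous acid, whose enol oxygen then attacks C3 of the alkyne activated by trivalent gold in a 6-endo-dig cycloisomerisation of the kind that converts ortho-alkynyl carbonyl compounds into isochromenes and 2-benzopyrylium salts, the 6-endo mode being favoured because C3 is the vinylogous acceptor position of the C6 enone and the product is the fully conjugated azaphilone chromophore.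

Step 15
Reactants: 18 azaphilone acetonide
Product: 19 tert-butyl (E)-3-[(7R,8R)-7,8-dihydroxy-7-methyl-6-oxo-7,8-dihydro-6H-isochromen-3-yl]prop-2-enoate
Conditions: AcOH/H2O (4:1), 45 °C
Reagents that add atoms: none
Why: Acid-catalysed ketal hydrolysis proceeds through the dioxolanyl oxocarbenium ion without breaking the C7–O or C8–O bond, so both stereocentres are retained, and aqueous acetic acid is mild enough to spare the tert-butyl ester.

Step 16
Reactants: 20 orsellinic acid
Product: 22 2,4-bis(4-methoxybenzyloxy)-6-methylbenzoic acid, via tris-PMB ester 21 (not isolated)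
Conditions: 4-methoxybenzyl chloride (3.5 equiv), K2CO3, Bu4NI (cat.), DMSO, 60 °C; then 4 M aqueous KOH, 90 °C; cold 1 M HCl to pH 3
Reagents that add atoms: 4-methoxybenzyl chloride, COc1ccc(CCl)cc1; potassium hydroxide, [K+].[OH-]
Why: Williamson O-alkylation converts both phenols and the carboxylate into 4-methoxybenzyl derivatives, after which hydroxide in hot aqueous DMSO saponifies the hindered ester while the aryl ethers stay intact.

Step 17
Reactants: 19 tert-butyl (E)-3-[(7R,8R)-7,8-dihydroxy-7-methyl-6-oxo-7,8-dihydro-6H-isochromen-3-yl]prop-2-enoate; 22 2,4-bis(4-methoxybenzyloxy)-6-methylbenzoic acid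
Product: 24 C8 ester of 19 with the bis-PMB orsellinate, via acid chloride 23 (not isolated)
Conditions: 22, 1-chloro-N,N,2-trimethylprop-1-en-1-amine, CH2Cl2, 0 °C to rt; then 19, DMAP, Et3N, CH2Cl2, 0 °C to rt
Reagents that add atoms: 1-chloro-N,N,2-trimethylprop-1-en-1-amine, CC(C)=C(Cl)N(C)C (its chlorine is carried only by intermediate 23)
Why: DMAP-catalysed acyl transfer through an acylpyridinium ion from the acid chloride, made under neutral conditions with the Ghosez chloroenamine so that the PMB ethers survive, should esterify the secondary C8 hydroxyl selectively because the tertiary C7 hydroxyl next to the ketone is far more hindered, and the C8–O bond is not broken so the configuration is retained.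

Step 18
Reactants: 24 C8 ester of 19 with the bis-PMB orsellinate
Product: 25 target
Conditions: CF3CO2H/CH2Cl2 (1:4), anisole (10 equiv), 0 °C to rt
Reagents that add atoms: none
Why: Acidolysis (SN1 cleavage) removes the tert-butyl ester as isobutene and both 4-methoxybenzyl ethers as benzyl cations trapped by anisole (Friedel–Crafts scavenging), while the azaphilone core, whose ring oxygen is tied up in vinylogous ester conjugation with the C6 ketone and so assists ionisation at C8 only weakly, should survive short exposure.

**Compound list**

1 | benzoic acid | O=C(O)c1ccccc1 | starting material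
2 | (1S,2R)-1,2-dihydroxycyclohexa-3,5-diene-1-carboxylic acid | OC(=O)[C@]1(O)C=CC=C[C@H]1O | intermediate
3 | (3aS,7aR)-2,2-dimethyl-3a,7a-dihydro-1,3-benzodioxole-3a-carboxylic acid (acetonide of 2) | OC(=O)[C@]1(OC(C)(C)O2)C=CC=C[C@H]12 | intermediate
4 | [(3aR,7aR)-2,2-dimethyl-3a,7a-dihydro-1,3-benzodioxol-3a-yl]methanol | OC[C@]1(OC(C)(C)O2)C=CC=C[C@H]12 | intermediate
5 | [(3aR,7aR)-2,2-dimethyl-3a,7a-dihydro-1,3-benzodioxol-3a-yl]methyl trifluoromethanesulfonate | FC(F)(F)S(=O)(=O)OC[C@]1(OC(C)(C)O2)C=CC=C[C@H]12 | intermediate
6 | (3aS,7aR)-2,2,3a-trimethyl-3a,7a-dihydro-1,3-benzodioxole (C7 methyl, C7/C8 cis acetonide, diene C8a=C4a–C5=C6) | C[C@]1(OC(C)(C)O2)C=CC=C[C@H]12 | intermediate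
7 | endoperoxide of 6: O–O bridge from C6 to C8a, cis to the C7 methyl and trans to the ketal oxygens; C4a=C5 alkene | C[C@@]1(OC(C)(C)O2)[C@H]2[C@H]3OO[C@@H]1C=C3 | intermediate
8 | hydroxy enone: C8a ketone, C4a=C5, C6 hydroxyl cis to the C7 methyl, C7/C8 cis acetonide | C[C@@]1(OC(C)(C)O2)[C@H]2C(=O)C=C[C@H]1O | intermediate
9 | α-iodo enone: 8 with iodine at C4a | C[C@@]1(OC(C)(C)O2)[C@H]2C(=O)C(I)=C[C@H]1O | intermediate
10 | 3-(trimethylsilyl)propynal | C[Si](C)(C)C#CC=O | starting material
11 | tert-butyl (triphenylphosphoranylidene)acetate | CC(C)(C)OC(=O)C=P(c1ccccc1)(c1ccccc1)c1ccccc1 | starting material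
12 | tert-butyl (E)-5-(trimethylsilyl)pent-2-en-4-ynoate | C[Si](C)(C)C#C/C=C/C(=O)OC(C)(C)C | intermediate
13 | tert-butyl (E)-pent-2-en-4-ynoate | C#C/C=C/C(=O)OC(C)(C)C | intermediate
14 | alkynyl enone: 8 with the (E)-C≡C–CH=CH–CO2tBu chain at C4a | C[C@@]1(OC(C)(C)O2)[C@H]2C(=O)C(C#C/C=C/C(=O)OC(C)(C)C)=C[C@H]1O | intermediate
15 | methoxymethylene dienol ether: 14 with C8a=C1H–OMe in place of the ketone (mixture of enol ether geometries) | C[C@@]1(OC(C)(C)O2)[C@H]2C(=COC)C(C#C/C=C/C(=O)OC(C)(C)C)=C[C@H]1O | intermediate
16 | methoxy dienone: 15 with the C6 carbinol oxidised to the ketone | C[C@@]1(OC(C)(C)O2)[C@H]2C(=COC)C(C#C/C=C/C(=O)OC(C)(C)C)=CC1=O | intermediate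
17 | hydroxymethylene dienone: 16 with C1–OH in place of C1–OMe (enol form, acetonide intact) | C[C@@]12OC(C)(C)O[C@@H]1C(=CO)C(C#C/C=C/C(=O)OC(C)(C)C)=CC2=O | intermediate
18 | azaphilone acetonide: 7,8-O-isopropylidene derivative of 19 | C[C@@]12OC(C)(C)O[C@@H]1C1=COC(/C=C/C(=O)OC(C)(C)C)=CC1=CC2=O | intermediate
19 | tert-butyl (E)-3-[(7R,8R)-7,8-dihydroxy-7-methyl-6-oxo-7,8-dihydro-6H-isochromen-3-yl]prop-2-enoate | O[C@@H]1C2=COC(/C=C/C(=O)OC(C)(C)C)=CC2=CC(=O)[C@]1(C)O | intermediate
20 | orsellinic acid (2,4-dihydroxy-6-methylbenzoic acid) | Cc1cc(O)cc(O)c1C(=O)O | starting material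
21 | 4-methoxybenzyl 2,4-bis(4-methoxybenzyloxy)-6-methylbenzoate | Cc1cc(OCc2ccc(OC)cc2)cc(OCc2ccc(OC)cc2)c1C(=O)OCc1ccc(OC)cc1 | intermediate
22 | 2,4-bis(4-methoxybenzyloxy)-6-methylbenzoic acid | Cc1cc(OCc2ccc(OC)cc2)cc(OCc2ccc(OC)cc2)c1C(=O)O | intermediate
23 | 2,4-bis(4-methoxybenzyloxy)-6-methylbenzoyl chloride | Cc1cc(OCc2ccc(OC)cc2)cc(OCc2ccc(OC)cc2)c1C(=O)Cl | intermediate
24 | tert-butyl (E)-3-[(7R,8R)-8-[2,4-bis(4-methoxybenzyloxy)-6-methylbenzoyl]oxy-7-hydroxy-7-methyl-6-oxo-7,8-dihydro-6H-isochromen-3-yl]prop-2-enoate | Cc1cc(OCc2ccc(OC)cc2)cc(OCc2ccc(OC)cc2)c1C(=O)O[C@@H]1C2=COC(/C=C/C(=O)OC(C)(C)C)=CC2=CC(=O)[C@]1(C)O | intermediate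
25 | (E)-3-[(7R,8R)-8-(2,4-dihydroxy-6-methylbenzoyl)oxy-7-hydroxy-7-methyl-6-oxo-7,8-dihydro-6H-isochromen-3-yl]prop-2-enoic acid | Cc1cc(O)cc(O)c1C(=O)O[C@@H]1C2=COC(/C=C/C(=O)O)=CC2=CC(=O)[C@]1(C)O | target

**Step count and risks**

Total step count: 18. Longest linear sequence: 15 steps (steps 1–8, 11–15, 17 and 18).

Steps most likely to fail:

Step 7. The amine may abstract the other bridgehead hydrogen (C6–H), which would put the ketone at C6 and the hydroxyl at C8a, or the γ-hydroxy enone may isomerise further under base to the saturated 1,4-dione. The fallback sets out from 7 and avoids the base-induced rearrangement. Reductive cleavage of the O–O bond with thiourea in MeOH at rt should give the cis-enediol F1. Site-selective oxidation of its less hindered allylic carbinol at C8a with activated MnO2 in CH2Cl2 (the C6 carbinol is shielded by the quaternary C7 and its cis methyl group) then leads back to the route at 8.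

Step 12. The ylide may enolise the hindered C8a ketone instead of adding to it, or add in conjugate fashion to the dienyne ester. The fallback sets out from 9 and reverses the order of the two carbon–carbon bond formations, so that the olefination is run on a ketone with no enoate in the molecule and a smaller α-substituent. Wittig methoxymethylenation of 9 under the conditions of step 12 should give the iodo dienol ether F2. Sonogashira coupling of F2 with 13 under the conditions of step 11 then comes back to the route at 15.

Step 14. During the acid hydrolysis the allylic C8 oxygen may ionise or be lost by β-elimination through the unveiled aldehyde before the ring closes, or the closure may be diverted to the 5-exo mode or to hydration of the alkyne. The fallback sets out from 14 and unmasks the C1 oxygen with fluoride instead of acid.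
- Olefination of 14 with [2-(trimethylsilyl)ethoxymethyl]triphenylphosphonium chloride and KN(SiMe3)2 should give the 2-(trimethylsilyl)ethyl dienol ether F3.
- Dess–Martin oxidation as in step 13 gives the 2-(trimethylsilyl)ethyl dienone F4.
- Bu4NF in THF at 0 °C then fragments the silylethyl group and releases the enolate of 17 without any acid.
- After buffering with AcOH, AuCl3 (5 mol %) closes the pyran ring and the sequence rejoins the route at 18.

Further compounds
F1 | step 7 | cis-enediol: 6,8a-diol from reductive opening of 7, both hydroxyls cis to the C7 methyl, C4a=C5 alkene, C7/C8 acetonide | C[C@@]1(OC(C)(C)O2)[C@H]2[C@@H](O)C=C[C@H]1O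
F2 | step 12 | iodo dienol ether: 9 with C8a=C1H–OMe in place of the ketone (mixture of enol ether geometries) | C[C@@]1(OC(C)(C)O2)[C@H]2C(=COC)C(I)=C[C@H]1O
F3 | step 14 | 2-(trimethylsilyl)ethyl dienol ether: analogue of 15 with OCH2CH2SiMe3 on C1 | C[C@@]1(OC(C)(C)O2)[C@H]2C(=COCC[Si](C)(C)C)C(C#C/C=C/C(=O)OC(C)(C)C)=C[C@H]1O
F4 | step 14 | 2-(trimethylsilyl)ethyl dienone: analogue of 16 with OCH2CH2SiMe3 on C1 | C[C@@]1(OC(C)(C)O2)[C@H]2C(=COCC[Si](C)(C)C)C(C#C/C=C/C(=O)OC(C)(C)C)=CC1=O
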